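**Plan**

1. Numbering: chain C1 (ester carbon) to C20 (CHBr). The oxolane is the ring O/C5/C6/C7/C8, read as its 2,5-trans isomer (5R,8S).
2. Cuts: C17=C18 (Wittig, C18–C20 from (E)-3-bromoacrolein), then C10–C11 (Sonogashira, C11–C17 from an E-iodoalkenol), then together the ring bond O–C5 and the chain bond C3–C4, last C8–C9 (acyl alkynylation).
3. Enabling feature: the oxolane with its C4 arm is a closed pent-4-en-1-ol (HO–C8–C7–C6–C5=C4) and C3–C1 is an acrylate unit on C4. One cobalt-catalysed aerobic cyclisation/Giese cascade therefore closes O–C5 and adds the whole ester arm.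
4. Forward: C4–C8 acid chloride + silylacetylene → ynone → (S)-carbinol → oxolane ester (the only ring, closed in the cascade) → ethynyl oxolane → enyne alcohol → phosphonium salt → bromodiene.
5. Stereochemistry: C8 by catalyst-controlled Noyori transfer hydrogenation; C5 from C8 through the 2,5-trans closure; E-C11=C12 by syn hydrozirconation; Z-C17=C18 by the lithium-free Wittig; E-C19=C20 carried in with the bromoenal.

Key step: step 3

Remark: (E)-3-bromoprop-2-enal is treated as too labile to buy; it is made fresh (steps 9–11) and used as a solution.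

**Step 1**
Reactants: 1 pent-4-enoyl chloride; 2 ethynyltrimethylsilane
Product: 3 1-(trimethylsilyl)hept-6-en-1-yn-3-one
Conditions: PdCl2(PPh3)2 (2 mol%), CuI (4 mol%), Et3N (1.2 equiv), THF, rt
Reagents that add atoms: none
Why: Acyl Sonogashira coupling, in which the acid chloride adds to zerovalent palladium and the copper acetylide transmetalates, should give the silyl ynone at room temperature without touching the terminal alkene.

**Step 2**
Reactants: 3 1-(trimethylsilyl)hept-6-en-1-yn-3-one
Product: 4 (3S)-1-(trimethylsilyl)hept-6-en-1-yn-3-ol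
Conditions: Ru[(S,S)-TsNCH(Ph)CH(Ph)NH](p-cymene) (1 mol%), iPrOH, rt
Reagents that add atoms: none
Why: Noyori asymmetric transfer hydrogenation of an alkynyl ketone, in which the (S,S)-TsDPEN ruthenium hydride places the alkyne where an aryl group sits in aryl ketones, should set the C8 carbinol as S by catalyst control and leave the isolated alkene and the silylalkyne alone.

**Step 3**
Reactants: 4 (3S)-1-(trimethylsilyl)hept-6-en-1-yn-3-ol; 5 methyl acrylate
Product: 6 methyl 4-[(2R,5S)-5-[(trimethylsilyl)ethynyl]oxolan-2-yl]butanoate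
Conditions: bis(4,4,4-trifluoro-1-phenylbutane-1,3-dionato)cobalt (5 mol%), methyl acrylate (10 equiv), 1,4-cyclohexadiene (10 equiv), air (1 atm), toluene, 60 °C
Reagents that add atoms: none
Why: The alkenol binds through oxygen to the cobalt complex, which dioxygen has raised from divalent to trivalent cobalt, and the C8 oxygen adds to C5 of the C4=C5 alkene to leave a primary radical on exocyclic C4; this nucleophilic radical adds to methyl acrylate and the resulting electrophilic α-ester radical takes a hydrogen atom from 1,4-cyclohexadiene. The closest known reaction type is the Mukaiyama-type cobalt-catalysed aerobic oxidative cyclisation of pent-4-en-1-ols run with Giese trapping and reductive termination (aerobic oxidation–radical addition cascade). The oxolane closes by 5-exo-trig C–O bond formation. C5 is the new stereocentre and is controlled by C8: in the chair-like arrangement of the cobalt-bound alkenol the silylalkynyl group on C8 should lie pseudo-equatorial, which places the new C5–C4 bond trans to it across the ring oxygen, in line with the behaviour of 1-aryl and 1-alkyl pent-4-en-1-ols. The step needs 2,5-trans selectivity and conjugate addition of the C4 radical in preference to capture by dioxygen, direct reduction or telomerisation; the first rests on the C8 substituent, the second on the polarity match between alkyl radical and excess acrylate, on air in place of pure dioxygen, and on the polarity-matched hydrogen transfer to the α-ester radical. The trans geometry also keeps the C4 radical out of reach of the silyl-capped alkyne, which stays a spectator.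

**Step 4**
Reactants: 6 methyl 4-[(2R,5S)-5-[(trimethylsilyl)ethynyl]oxolan-2-yl]butanoate
Product: 7 methyl 4-[(2R,5S)-5-ethynyloxolan-2-yl]butanoate
Conditions: K2CO3 (0.2 equiv), dry MeOH, rt
Reagents that add atoms: none
Why: Base-catalysed methanolysis of the C(sp)–Si bond frees the terminal alkyne, ester exchange is degenerate in methanol, and neither oxolane stereocentre is acidic enough to epimerise.

**Step 5**
Reactants: 8 hept-6-yn-1-ol
Product: 10 (6E)-7-iodohept-6-en-1-ol, via alkenylzirconocene chloride 9 (not isolated)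
Conditions: Cp2Zr(H)Cl (2.2 equiv), THF, rt; then I2 (1.1 equiv), 0 °C; aqueous work-up
Reagents that add atoms: iodine, II
Why: Hydrozirconation–iodination, in which the first equivalent of Cp2Zr(H)Cl is spent on the O–H and the second adds syn and anti-Markovnikov across the terminal alkyne before iodinolysis with retention, should fix the E geometry of C11=C12.

**Step 6**
Reactants: 7 methyl 4-[(2R,5S)-5-ethynyloxolan-2-yl]butanoate; 10 (6E)-7-iodohept-6-en-1-ol
Product: 11 methyl 4-[(2R,5S)-5-[(3E)-9-hydroxynon-3-en-1-yn-1-yl]oxolan-2-yl]butanoate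
Conditions: Pd(PPh3)4 (3 mol%), CuI (6 mol%), Et3N, THF, rt, degassed
Reagents that add atoms: none
Why: Sonogashira coupling joins the terminal alkyne to the E-iodoalkene with retention of alkene geometry, and the ester, the free alcohol and the propargylic ether centre are inert under the mild amine conditions.

**Step 7**
Reactants: 11 methyl 4-[(2R,5S)-5-[(3E)-9-hydroxynon-3-en-1-yn-1-yl]oxolan-2-yl]butanoate
Product: 12 methyl 4-[(2R,5S)-5-[(3E)-9-iodonon-3-en-1-yn-1-yl]oxolan-2-yl]butanoate
Conditions: PPh3, I2, imidazole, CH2Cl2, 0 °C → rt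
Reagents that add atoms: iodine, II
Why: Appel-type iodination (Garegg–Samuelsson conditions) converts the primary alcohol into the iodide by SN2 displacement of the alkoxyphosphonium ion without affecting the enyne, the ester or the ring.

**Step 8**
Reactants: 12 methyl 4-[(2R,5S)-5-[(3E)-9-iodonon-3-en-1-yn-1-yl]oxolan-2-yl]butanoate
Product: 13 {(6E)-9-[(2S,5R)-5-(4-methoxy-4-oxobutyl)oxolan-2-yl]non-6-en-8-yn-1-yl}triphenylphosphonium iodide
Conditions: PPh3 (1.5 equiv), MeCN, 80 °C
Reagents that add atoms: triphenylphosphine, c1ccc(cc1)P(c1ccccc1)c1ccccc1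
Why: SN2 quaternisation of triphenylphosphine by the primary iodide gives the Wittig salt, and no other electrophilic site in the molecule competes.

**Step 9**
Reactants: 14 prop-2-ynoic acid
Product: 15 (2E)-3-bromoprop-2-enoic acid
Conditions: 48% aq HBr, 95 °C
Reagents that add atoms: hydrogen bromide, Br
Why: Hydrobromination of the ynoic acid by conjugate addition of bromide should, on heating in the acid, equilibrate to the more stable E acid, which sets the C19=C20 geometry.

**Step 10**
Reactants: 15 (2E)-3-bromoprop-2-enoic acid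
Product: 16 (2E)-3-bromoprop-2-en-1-ol
Conditions: BH3·THF (1.1 equiv), THF, 0 °C → rt; aqueous work-up
Reagents that add atoms: none
Why: Borane reduces the carboxylic acid through its acyloxyborane faster than it hydroborates the electron-poor bromoalkene, which should keep the C–Br bond and the E geometry.

**Step 11**
Reactants: 16 (2E)-3-bromoprop-2-en-1-ol
Product: 17 (2E)-3-bromoprop-2-enal
Conditions: MnO2 (10 equiv), CH2Cl2, rt; filtered and used as a solution
Reagents that add atoms: none
Why: MnO2 oxidation of the allylic alcohol stops at the enal and does not isomerise the E double bond.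

**Step 12**
Reactants: 13 {(6E)-9-[(2S,5R)-5-(4-methoxy-4-oxobutyl)oxolan-2-yl]non-6-en-8-yn-1-yl}triphenylphosphonium iodide; 17 (2E)-3-bromoprop-2-enal
Product: 19 methyl 4-[(2R,5S)-5-[(3E,9Z,11E)-12-bromododeca-3,9,11-trien-1-yn-1-yl]oxolan-2-yl]butanoate, via phosphonium ylide 18 (not isolated)
Conditions: NaN(SiMe3)2 (1.0 equiv), THF, −78 °C; then 17 (1.3 equiv), −78 °C → 0 °C
Reagents that add atoms: none
Why: Wittig olefination with a non-stabilised ylide under lithium-free conditions passes through the kinetically favoured cis-oxaphosphetane and should give the Z C17=C18 bond, while the E bromoalkene of the enal is carried over unchanged and 1,2-addition to the aldehyde outruns attack at the methyl ester.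

**Compound list**

1 | pent-4-enoyl chloride | C=CCCC(=O)Cl | starting material
2 | ethynyltrimethylsilane | C#C[Si](C)(C)C | starting material
3 | 1-(trimethylsilyl)hept-6-en-1-yn-3-one | C=CCCC(=O)C#C[Si](C)(C)C | intermediate
4 | (3S)-1-(trimethylsilyl)hept-6-en-1-yn-3-ol | C=CCC[C@H](O)C#C[Si](C)(C)C | intermediate
5 | methyl acrylate | C=CC(=O)OC | starting material
6 | methyl 4-[(2R,5S)-5-[(trimethylsilyl)ethynyl]oxolan-2-yl]butanoate (2,5-trans) | COC(=O)CCC[C@@H]1CC[C@@H](C#C[Si](C)(C)C)O1 | intermediate
7 | methyl 4-[(2R,5S)-5-ethynyloxolan-2-yl]butanoate | COC(=O)CCC[C@@H]1CC[C@@H](C#C)O1 | intermediate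
8 | hept-6-yn-1-ol | C#CCCCCCO | starting material
9 | (E)-alkenylzirconocene chloride of 8, hydroxyl held as its zirconocene chloride alkoxide (not isolated) | Cl[Zr](OCCCCC/C=C/[Zr](Cl)(C1C=CC=C1)C1C=CC=C1)(C1C=CC=C1)C1C=CC=C1 | intermediate
10 | (6E)-7-iodohept-6-en-1-ol | OCCCCC/C=C/I | intermediate
11 | methyl 4-[(2R,5S)-5-[(3E)-9-hydroxynon-3-en-1-yn-1-yl]oxolan-2-yl]butanoate | COC(=O)CCC[C@@H]1CC[C@@H](C#C/C=C/CCCCCO)O1 | intermediate
12 | methyl 4-[(2R,5S)-5-[(3E)-9-iodonon-3-en-1-yn-1-yl]oxolan-2-yl]butanoate | COC(=O)CCC[C@@H]1CC[C@@H](C#C/C=C/CCCCCI)O1 | intermediate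
13 | {(6E)-9-[(2S,5R)-5-(4-methoxy-4-oxobutyl)oxolan-2-yl]non-6-en-8-yn-1-yl}triphenylphosphonium iodide | COC(=O)CCC[C@@H]1CC[C@@H](C#C/C=C/CCCCC[P+](c2ccccc2)(c2ccccc2)c2ccccc2)O1.[I-] | intermediate
14 | prop-2-ynoic acid (propiolic acid) | C#CC(=O)O | starting material
15 | (2E)-3-bromoprop-2-enoic acid | OC(=O)/C=C/Br | intermediate
16 | (2E)-3-bromoprop-2-en-1-ol | OC/C=C/Br | intermediate
17 | (2E)-3-bromoprop-2-enal | O=C/C=C/Br | intermediate
18 | phosphonium ylide of 13 (not isolated) | COC(=O)CCC[C@@H]1CC[C@@H](C#C/C=C/CCCCC=P(c2ccccc2)(c2ccccc2)c2ccccc2)O1 | intermediate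
19 | methyl 4-[(2R,5S)-5-[(3E,9Z,11E)-12-bromododeca-3,9,11-trien-1-yn-1-yl]oxolan-2-yl]butanoate (CNP0231094.1) | COC(=O)CCC[C@@H]1CC[C@@H](C#C/C=C/CCCC/C=C\C=C\Br)O1 | target

**Step count**

Total step count: 12
Longest linear sequence: 8 steps (steps 1, 2, 3, 4, 6, 7, 8, 12)

**Steps most likely to fail**

Step 3. The C4 radical may be captured by dioxygen or reduced directly by the hydrogen donor before it adds to the acrylate, and the α-ester radical may telomerise. The fallback separates ring closure from C–C bond formation and sets out from 4. Compound 4 is cyclised under hydroxylating Mukaiyama conditions (bis(1-morpholinocarbamoyl-4,4-dimethyl-1,3-pentanedionato)cobalt, O2 1 atm, tBuOOH cat., iPrOH, 55 °C), where dioxygen is the only trap, to give [(2S,5S)-5-[(trimethylsilyl)ethynyl]oxolan-2-yl]methanol F1. Iodination (PPh3, I2, imidazole, CH2Cl2) gives trimethyl{[(2S,5S)-5-(iodomethyl)oxolan-2-yl]ethynyl}silane F2. Tin-mediated Giese addition (Bu3SnH by slow addition, AIBN, methyl acrylate in excess, benzene, 80 °C) then comes back to the route at 6.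

Step 12. Z selectivity may erode, the ylide may attack the bromine-bearing carbon of the enal by addition–elimination, and the enal may polymerise. The fallback builds the diene by cross-coupling and sets out from 11. Dess–Martin oxidation (CH2Cl2, rt) gives methyl 4-[(2R,5S)-5-[(3E)-9-oxonon-3-en-1-yn-1-yl]oxolan-2-yl]butanoate F3. Stork–Zhao olefination ((iodomethyl)triphenylphosphonium iodide, NaN(SiMe3)2, THF/DMPU, −78 °C) gives methyl 4-[(2R,5S)-5-[(3E,9Z)-10-iododeca-3,9-dien-1-yn-1-yl]oxolan-2-yl]butanoate F4. Stille coupling with (E)-1,2-bis(tributylstannyl)ethene in excess (PdCl2(MeCN)2, DMF, rt) gives methyl 4-[(2R,5S)-5-[(3E,9Z,11E)-12-(tributylstannyl)dodeca-3,9,11-trien-1-yn-1-yl]oxolan-2-yl]butanoate F5. Bromodestannylation with retention (NBS, MeCN, 0 °C) comes back to the route at 19.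

Step 10. Hydroboration of the bromoalkene or loss of bromide may accompany reduction of the acid. The fallback changes the oxidation-level sequence and sets out from 15. Fischer esterification (MeOH, H2SO4 cat., reflux) gives methyl (2E)-3-bromoprop-2-enoate F6, and reduction with iBu2AlH (2.2 equiv, CH2Cl2, −78 °C) comes back to the route at 16.

**Further compounds**

F1 | step 3 | [(2S,5S)-5-[(trimethylsilyl)ethynyl]oxolan-2-yl]methanol | OC[C@@H]1CC[C@@H](C#C[Si](C)(C)C)O1
F2 | step 3 | trimethyl{[(2S,5S)-5-(iodomethyl)oxolan-2-yl]ethynyl}silane | IC[C@@H]1CC[C@@H](C#C[Si](C)(C)C)O1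
F3 | step 12 | methyl 4-[(2R,5S)-5-[(3E)-9-oxonon-3-en-1-yn-1-yl]oxolan-2-yl]butanoate | COC(=O)CCC[C@@H]1CC[C@@H](C#C/C=C/CCCCC=O)O1
F4 | step 12 | methyl 4-[(2R,5S)-5-[(3E,9Z)-10-iododeca-3,9-dien-1-yn-1-yl]oxolan-2-yl]butanoate | COC(=O)CCC[C@@H]1CC[C@@H](C#C/C=C/CCCC/C=C\I)O1
F5 | step 12 | methyl 4-[(2R,5S)-5-[(3E,9Z,11E)-12-(tributylstannyl)dodeca-3,9,11-trien-1-yn-1-yl]oxolan-2-yl]butanoate | COC(=O)CCC[C@@H]1CC[C@@H](C#C/C=C/CCCC/C=C\C=C\[Sn](CCCC)(CCCC)CCCC)O1
F6 | step 10 | methyl (2E)-3-bromoprop-2-enoate | COC(=O)/C=C/Br
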